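Compound numbers 1–10 are those of the steps and of the compound list. Lactone atoms are numbered O1, C2 (carbonyl), C3, C4, C5. Ring A is the 3,4-dimethoxyphenyl ring and ring B the 3,4,5-trimethoxyphenyl ring.

## Analysis of the target

The target 10 is a single γ-butyrolactone (oxolan-2-one) with a ring A benzyl group on C3 and a ring B benzyl group on C4; there is no other ring. It has two adjacent stereocentres, C3 and C4, both R, which places the two benzyl groups trans. C3 is α to the carbonyl and can be epimerised, and the trans arrangement is the more stable one, so C3 can be corrected late. C4 cannot be corrected once it is made, and its three carbon branches (CH2O, CH2Ar, CH–C=O) are similar in size and carry no directing heteroatom, so setting its absolute configuration is the real difficulty. The lactone is sensitive to nucleophiles, hydride and strong aqueous base. The two electron-rich arenes are sensitive to oxidants and to strong acid, where a benzylic cation next to ring B would cyclise onto ring A. The strategy rests on C3, C4 and the benzylic carbon between C4 and ring B: a bond from C3 to that benzylic carbon turns them into a cyclopropane fused to the lactone. That extra bond is the only cyclopropane bond that is both benzylic and α to the carbonyl, so it can be removed selectively, and the bicycle itself is the product of a carbene adding to a cinnamyl ester.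

## Retrosynthetic reasoning

**10 from 9.** No bond is cut. The configuration at C3 is left open, because base equilibration of the lactone enolate should funnel either C3 epimer of 9 to the trans compound 10. This reduces the stereochemical problem to C4 alone.

**9 from 8.** A bond is added in the retrosynthetic direction, from C3 to the ring B benzylic carbon, which gives the 3-oxabicyclo[3.1.0]hexan-2-one 8. This is the one extra bond that makes both benzyl-bearing carbons part of a carbene-addition retron. In the forward direction the reduction has to cleave C1–C6 of 8 and leave C5–C6 (benzylic only) and C1–C5 (α-carbonyl only) intact.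

**8 from 7.** The C1–C5 and C1–C6 bonds of 8 are cut together (C3–C4 and C3–benzylic in lactone numbering). This gives a carbene at the future C3 and an E alkene, joined through the ester oxygen, that is, the cinnamyl α-diazo ester 7. The gain is two C–C bonds, both rings and the C4 stereocentre in one catalytic step. The forward reaction has to select one alkene face and has to outrun hydride migration in the carbene.

**7 from 5.** The diazo group is traced back to the α-methylene of the saturated ester 5. A simple ester is not acidic enough for direct diazo transfer, so the forward step needs a temporary activating acyl group that leaves again.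

**5 from 3 and 4.** The ester C–O bond is cut. This is the convergent point: alcohol 3 brings ring B and the alkene, acid 4 brings ring A and the future carbene carbon. The forward esterification must be non-acidic, because 3 ionises easily to an allylic cation.

**3 from 2 from 1.** These are functional group changes only: the allylic alcohol 3 comes from 1,2-reduction of the ester 2, which comes from the commercial acid 1 with its E geometry already in place.

## Alternatives that were turned down

**Alternative 1:** The O1–C5 bond is traced to oxygen insertion into the prochiral cyclobutanone A1, 3-(3,4,5-trimethoxybenzyl)cyclobutan-1-one, and the ring A benzyl group is added last.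
- Forward: a catalytic enantioselective Baeyer–Villiger oxidation of A1 inserts oxygen into one of the two enantiotopic C(O)–CH2 bonds and gives the lactone A2, (R)-4-(3,4,5-trimethoxybenzyl)oxolan-2-one. The enolate of A2 is then alkylated by 3,4-dimethoxybenzyl bromide A3 anti to the C4 substituent.
- For: A1 is reachable in two operations from an allylarene by ketene [2+2] cycloaddition and dechlorination; the final alkylation sets C3 trans kinetically, with no equilibration; the route is shorter than the chosen one.
- Against: the catalyst has to tell apart two ring CH2 groups that differ only through a substituent two bonds from the carbonyl, insulated by a flexible CH2. The migrating step therefore sees a weak steric bias, and a 3-benzyl cyclobutanone is a less favourable case than a 3-aryl one. A peroxide is also used next to an electron-rich arene.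
- Comparison: Alternative 1 is stronger on step count and on C3 control. The chosen strategy instead creates C4 at the carbon that forms the new bond, in direct contact with the chiral ligands, and needs no labile benzylic bromide.

**Alternative 2:** The ring B–CH2 bond and the C3–CH2 (ring A) bond are cut, and C4 comes from the chiral pool in the bicyclic lactone ester A4, methyl (1S,5R)-2-oxo-3-oxabicyclo[3.1.0]hexane-1-carboxylate, itself assembled from a malonate diester and an enantiopure epihalohydrin.
- Forward: the Grignard reagent A5 (3,4,5-trimethoxyphenylmagnesium bromide) with catalytic CuI (copper monoiodide) opens the cyclopropane of A4 at its CH2. The malonate-type enolate is benzylated in the same pot by A3 to give A6, methyl (3R,4R)-3-(3,4-dimethoxybenzyl)-2-oxo-4-(3,4,5-trimethoxybenzyl)oxolane-3-carboxylate. Krapcho dealkoxycarbonylation would then lead to 10.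
- For: the absolute configuration at C4 is bought, not induced; three components are joined in one flask; the sequence is the shortest of all four.
- Against: a stoichiometric aryl Grignard must attack the cyclopropane CH2 and not the two carbonyl groups; a hindered, stabilised enolate must be C-alkylated by a labile bromide; a quaternary centre and an ester carbon are built only to be removed at high temperature, after which C3 still has to end trans.
- Comparison: Alternative 2 is stronger on step count and on certainty of configuration. The chosen strategy offers catalytic creation of the stereocentre from two stable, achiral carboxylic acids, no stoichiometric organometallic, and no sacrificial carbon.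

**Alternative 3:** The C2–C3 and C2–O1 bonds are cut, with C2 coming from carbon monoxide. The precursor is the homopropargylic alcohol A7, (R)-4-(3,4-dimethoxyphenyl)-2-(3,4,5-trimethoxybenzyl)but-3-yn-1-ol.
- Forward: under carbon monoxide with Pd(OAc)2 (divalent palladium), 1,4-bis(diphenylphosphino)butane and an acid co-catalyst, syn hydro-alkoxycarbonylation of the alkyne closes the lactone as A8, (R,E)-3-(3,4-dimethoxybenzylidene)-4-(3,4,5-trimethoxybenzyl)oxolan-2-one. Reduction of the exocyclic alkene follows.
- For: the carbonyl comes from a one-carbon feedstock; ring A can be attached late by cross-coupling to a terminal alkyne; the E geometry follows from the syn addition.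
- Against: the key step creates no stereocentre, so C4 must be built into A7 by a separate asymmetric sequence of several steps. Reduction of A8 delivers hydrogen to C3 from the face away from the C4 benzyl group, which gives mainly the cis lactone, so the same epimerisation is needed as in the chosen route. Pressurised carbon monoxide is required.
- Comparison: Alternative 3 is more modular in ring A. The chosen strategy is shorter and makes the ring, both C–C bonds and C4 in the same step.

Key step: step 5

Assumption: One enantiomer of Rh2(PTTL)4 is taken to favour the alkene face that leads to the (1S,5R,6S) bicycle 8. A calibration run on this tethered substrate settles the choice.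

## Route

**Step 1**
Reactants: 1 (E)-3-(3,4,5-trimethoxyphenyl)prop-2-enoic acid (3,4,5-trimethoxycinnamic acid)
Product: 2 methyl (E)-3-(3,4,5-trimethoxyphenyl)prop-2-enoate
Conditions: MeOH, H2SO4 (cat.), reflux
Reagents that add atoms: methanol, CO
Why: Fischer esterification; excess methanol drives the equilibrium and the conjugated E alkene is not affected by the acid.

**Step 2**
Reactants: 2 methyl (E)-3-(3,4,5-trimethoxyphenyl)prop-2-enoate
Product: 3 (E)-3-(3,4,5-trimethoxyphenyl)prop-2-en-1-ol
Conditions: i-Bu2AlH (2.2 equiv), CH2Cl2, −78 → 0 °C; aq. KNaC4H4O6 (potassium sodium tartrate)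
Reagents that add atoms: none
Why: 1,2-reduction of an α,β-unsaturated ester by a dialkylaluminium hydride, which should give the allylic alcohol without touching the alkene or its geometry.

**Step 3**
Reactants: 3 (E)-3-(3,4,5-trimethoxyphenyl)prop-2-en-1-ol; 4 3-(3,4-dimethoxyphenyl)propanoic acid
Product: 5 (E)-3-(3,4,5-trimethoxyphenyl)prop-2-en-1-yl 3-(3,4-dimethoxyphenyl)propanoate
Conditions: DCC, DMAP (cat.), CH2Cl2, 0 °C → rt
Reagents that add atoms: none
Why: Steglich esterification; the neutral carbodiimide conditions avoid ionisation of the electron-rich cinnamyl alcohol, which an acid-catalysed esterification would risk.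

**Step 4**
Reactants: 5 (E)-3-(3,4,5-trimethoxyphenyl)prop-2-en-1-yl 3-(3,4-dimethoxyphenyl)propanoate
Product: 7 (E)-3-(3,4,5-trimethoxyphenyl)prop-2-en-1-yl 2-diazo-3-(3,4-dimethoxyphenyl)propanoate, via α-trifluoroacetyl ester 6 (not isolated)
Conditions: LiN(SiMe3)2, THF, −78 °C; CF3CO2CH2CF3, −78 °C; cold dil. aq. HCl work-up; then MsN3, Et3N, H2O, MeCN, rt
Reagents that add atoms: methanesulfonyl azide, CS(=O)(=O)N=[N+]=[N-] (the two nitrogen atoms of 7); 2,2,2-trifluoroethyl trifluoroacetate, O=C(OCC(F)(F)F)C(F)(F)F (the CF3CO group of 6 only)
Why: Detrifluoroacetylative diazo transfer; the ester enolate is C-acylated at −78 °C, below the temperature at which an allyl ester enolate undergoes Ireland–Claisen rearrangement, and the activated β-keto ester 6 then takes the diazo group from the sulfonyl azide while the trifluoroacetyl group leaves on the sulfonamide.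

**Step 5**
Reactants: 7 (E)-3-(3,4,5-trimethoxyphenyl)prop-2-en-1-yl 2-diazo-3-(3,4-dimethoxyphenyl)propanoate
Product: 8 (1S,5R,6S)-1-(3,4-dimethoxybenzyl)-6-(3,4,5-trimethoxyphenyl)-3-oxabicyclo[3.1.0]hexan-2-one
Conditions: Rh2(PTTL)4 [dirhodium tetrakis(N-phthaloyl-tert-leucinate)] (1 mol %, the antipode that furnishes the (1S,5R,6S) bicycle), CH2Cl2, −78 → −40 °C, slow addition of 7
Reagents that add atoms: none
Why: Rh2(PTTL)4 (divalent rhodium) decomposes 7 with loss of N2 to an electrophilic rhodium carbene that adds to the tethered E alkene in a concerted, asynchronous [2+1] manner; the closest known reaction type is the enantioselective intramolecular cyclopropanation of allylic diazo esters by chiral dirhodium carboxylates and carboxamidates. The lactone closes in a 5-exo sense when the carbene carbon bonds to the near alkene carbon (the later C3–C4 bond), and the three-membered ring closes in the same event through the second bond to the far, benzylic carbon. C5 (the later C4) is set by the alkene face that the chiral ligand wall of the catalyst leaves open to the carbene; C1 follows from the cis ring fusion that the three-atom ester tether enforces; C6 follows from suprafacial addition with retention of the E geometry, which puts ring B exo. Only one independent stereochemical choice is therefore made, and it is made at the reacting carbon. The step needs chemoselectivity for alkene addition over 1,2-hydride migration from the benzylic CH2 next to the carbene carbon; the bulky phthalimido-tert-leucinate ligands and the low temperature disfavour the migration, slow addition keeps carbene dimerisation down, and the electron-rich styrenyl alkene is a matched partner for the electrophilic carbene.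

**Step 6**
Reactants: 8 (1S,5R,6S)-1-(3,4-dimethoxybenzyl)-6-(3,4,5-trimethoxyphenyl)-3-oxabicyclo[3.1.0]hexan-2-one
Product: 9 (4R)-3-(3,4-dimethoxybenzyl)-4-(3,4,5-trimethoxybenzyl)oxolan-2-one, mixture of C3 epimers
Conditions: H2 (3 atm), 10% Pd/C, EtOAc, rt
Reagents that add atoms: none
Why: Catalytic hydrogenolysis of an activated cyclopropane; C1–C6 is the only bond that is both benzylic and α to the carbonyl, and its cleavage also relieves the cis interaction between the C1 benzyl group and ring B. C5 is not involved, so the future C4 keeps its configuration, while the configuration at the new C3–H is not relied on (retention at C1 would give 10 directly, inversion its C3 epimer).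

**Step 7**
Reactants: 9 (4R)-3-(3,4-dimethoxybenzyl)-4-(3,4,5-trimethoxybenzyl)oxolan-2-one, mixture of C3 epimers
Product: 10 (3R,4R)-3-(3,4-dimethoxybenzyl)-4-(3,4,5-trimethoxybenzyl)oxolan-2-one
Conditions: DBU, toluene, 80 °C
Reagents that add atoms: none
Why: Base-mediated epimerisation through the lactone enolate; the trans-3,4-disubstituted lactone is the thermodynamically preferred epimer, and C4 carries no acidic hydrogen, so its R configuration fixes C3 as R.

## Compound list

1 | (E)-3-(3,4,5-trimethoxyphenyl)prop-2-enoic acid | COc1cc(/C=C/C(=O)O)cc(OC)c1OC | starting material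
2 | methyl (E)-3-(3,4,5-trimethoxyphenyl)prop-2-enoate | COC(=O)/C=C/c1cc(OC)c(OC)c(OC)c1 | intermediate
3 | (E)-3-(3,4,5-trimethoxyphenyl)prop-2-en-1-ol | OC/C=C/c1cc(OC)c(OC)c(OC)c1 | intermediate
4 | 3-(3,4-dimethoxyphenyl)propanoic acid | COc1ccc(CCC(=O)O)cc1OC | starting material
5 | (E)-3-(3,4,5-trimethoxyphenyl)prop-2-en-1-yl 3-(3,4-dimethoxyphenyl)propanoate | COc1ccc(CCC(=O)OC/C=C/c2cc(OC)c(OC)c(OC)c2)cc1OC | intermediate
6 | (E)-3-(3,4,5-trimethoxyphenyl)prop-2-en-1-yl 2-(3,4-dimethoxybenzyl)-4,4,4-trifluoro-3-oxobutanoate | COc1ccc(CC(C(=O)C(F)(F)F)C(=O)OC/C=C/c2cc(OC)c(OC)c(OC)c2)cc1OC | intermediate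
7 | (E)-3-(3,4,5-trimethoxyphenyl)prop-2-en-1-yl 2-diazo-3-(3,4-dimethoxyphenyl)propanoate | COc1ccc(CC(=[N+]=[N-])C(=O)OC/C=C/c2cc(OC)c(OC)c(OC)c2)cc1OC | intermediate
8 | (1S,5R,6S)-1-(3,4-dimethoxybenzyl)-6-(3,4,5-trimethoxyphenyl)-3-oxabicyclo[3.1.0]hexan-2-one | O=C1OC[C@@H]2[C@@H](c3cc(OC)c(OC)c(OC)c3)[C@]12Cc1ccc(OC)c(OC)c1 | intermediate
9 | (4R)-3-(3,4-dimethoxybenzyl)-4-(3,4,5-trimethoxybenzyl)oxolan-2-one, mixture of C3 epimers | COc1ccc(CC2C(=O)OC[C@@H]2Cc2cc(OC)c(OC)c(OC)c2)cc1OC | intermediate
10 | (3R,4R)-3-(3,4-dimethoxybenzyl)-4-(3,4,5-trimethoxybenzyl)oxolan-2-one | COc1ccc(C[C@H]2C(=O)OC[C@@H]2Cc2cc(OC)c(OC)c(OC)c2)cc1OC | target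

## Step count and least certain steps

Total step count: 7. Longest linear sequence: 7 steps (1 to 10); acid 4 enters as purchased in step 3.

**Step 5 (key step).** The most likely failure is 1,2-hydride migration in the rhodium carbene outrunning the cyclisation. The benzylic hydrogens sit next to the carbene carbon at all times, whereas the ester must first rotate into its less populated s-cis conformation before the alkene can reach the carbene. The second risk is poor enantiofacial selection, because the tether restricts the approach of the alkene to the catalyst. The fallback sets out from 3 and comes back at 10; it keeps the cyclopropanation and hydrogenolysis but leaves the ring A benzyl group out of the carbene precursor. Alcohol 3 is acylated with bromoacetyl bromide (NaHCO3, MeCN) to give (E)-3-(3,4,5-trimethoxyphenyl)prop-2-en-1-yl 2-bromoacetate F1. With N,N'-ditosylhydrazine and DBU in THF this gives (E)-3-(3,4,5-trimethoxyphenyl)prop-2-en-1-yl 2-diazoacetate F2, which has no β-hydrogen to migrate. Intramolecular cyclopropanation with Rh2(4R-MPPIM)4 (dirhodium tetrakis[methyl (4R)-2-oxo-1-(3-phenylpropanoyl)imidazolidine-4-carboxylate], divalent rhodium; or its mirror image, whichever gives the 5R series) in CH2Cl2 should give (1S,5R,6R)-6-(3,4,5-trimethoxyphenyl)-3-oxabicyclo[3.1.0]hexan-2-one F3. Hydrogenolysis (H2, Pd/C, EtOAc) opens it to (R)-4-(3,4,5-trimethoxybenzyl)oxolan-2-one F4, the same compound as A2. Its lithium enolate (LiN(SiMe3)2, THF, −78 °C) is alkylated by 3,4-dimethoxybenzyl bromide (A3) on the face away from the C4 substituent, which gives 10 with the trans arrangement set kinetically, so that steps 6 and 7 are not needed either.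

**Step 4.** The most likely failure is incomplete C-acylation of the ester enolate, which is acylated less readily than a ketone enolate, or [3,3]-sigmatropic rearrangement of the cinnamyl ester enolate if the temperature rises. Either would leave material that does not accept the diazo group. The fallback sets out from 3 and comes back at 7 and does not use an ester enolate. Alcohol 3 is heated with 2,2,6-trimethyl-4H-1,3-dioxin-4-one (toluene, 110 °C) to give (E)-3-(3,4,5-trimethoxyphenyl)prop-2-en-1-yl 3-oxobutanoate F5. C-alkylation with 3,4-dimethoxybenzyl bromide (A3) and K2CO3 in acetone gives (E)-3-(3,4,5-trimethoxyphenyl)prop-2-en-1-yl 2-(3,4-dimethoxybenzyl)-3-oxobutanoate F6. Deacylative diazo transfer (4-acetamidobenzenesulfonyl azide, DBU, MeCN, 0 °C → rt) then gives 7.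

**Step 6.** The most likely failure is cleavage of the other benzylic cyclopropane bond, C5–C6, which is less hindered because C1 is quaternary and which would lead to a 3,3-disubstituted lactone skeleton. The reaction could also fail to start if the quaternary centre prevents adsorption on the metal. The fallback sets out from 8 and comes back at 9 and replaces surface hydrogenolysis by single-electron reduction: SmI2 (samarium diiodide, divalent samarium) in THF/HMPA with t-BuOH at −78 °C → rt. Electron transfer to the lactone carbonyl gives a radical anion that can fragment only across C1–C6, towards the benzylic radical stabilised by ring B. A second electron and protonation then give 9, and step 7 follows as before. No new compound is made on this path.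

## Further compounds

F1 | step 5 | (E)-3-(3,4,5-trimethoxyphenyl)prop-2-en-1-yl 2-bromoacetate | O=C(CBr)OC/C=C/c1cc(OC)c(OC)c(OC)c1
F2 | step 5 | (E)-3-(3,4,5-trimethoxyphenyl)prop-2-en-1-yl 2-diazoacetate | [N-]=[N+]=CC(=O)OC/C=C/c1cc(OC)c(OC)c(OC)c1
F3 | step 5 | (1S,5R,6R)-6-(3,4,5-trimethoxyphenyl)-3-oxabicyclo[3.1.0]hexan-2-one | O=C1OC[C@@H]2[C@@H](c3cc(OC)c(OC)c(OC)c3)[C@H]12
F4 | step 5 | (R)-4-(3,4,5-trimethoxybenzyl)oxolan-2-one | O=C1OC[C@H](Cc2cc(OC)c(OC)c(OC)c2)C1
F5 | step 4 | (E)-3-(3,4,5-trimethoxyphenyl)prop-2-en-1-yl 3-oxobutanoate | CC(=O)CC(=O)OC/C=C/c1cc(OC)c(OC)c(OC)c1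
F6 | step 4 | (E)-3-(3,4,5-trimethoxyphenyl)prop-2-en-1-yl 2-(3,4-dimethoxybenzyl)-3-oxobutanoate | COc1ccc(CC(C(C)=O)C(=O)OC/C=C/c2cc(OC)c(OC)c(OC)c2)cc1OC
F0 | step 6 | none | none
A1 | alternative 1 | 3-(3,4,5-trimethoxybenzyl)cyclobutan-1-one | O=C1CC(Cc2cc(OC)c(OC)c(OC)c2)C1
A2 | alternative 1 | (R)-4-(3,4,5-trimethoxybenzyl)oxolan-2-one | O=C1OC[C@H](Cc2cc(OC)c(OC)c(OC)c2)C1
A3 | alternative 1 | 3,4-dimethoxybenzyl bromide | COc1ccc(CBr)cc1OC
A4 | alternative 2 | methyl (1S,5R)-2-oxo-3-oxabicyclo[3.1.0]hexane-1-carboxylate | O=C1OC[C@@H]2C[C@]12C(=O)OC
A5 | alternative 2 | 3,4,5-trimethoxyphenylmagnesium bromide | COc1cc([Mg]Br)cc(OC)c1OC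
A6 | alternative 2 | methyl (3R,4R)-3-(3,4-dimethoxybenzyl)-2-oxo-4-(3,4,5-trimethoxybenzyl)oxolane-3-carboxylate | COc1ccc(C[C@@]2(C(=O)OC)C(=O)OC[C@@H]2Cc2cc(OC)c(OC)c(OC)c2)cc1OC
A7 | alternative 3 | (R)-4-(3,4-dimethoxyphenyl)-2-(3,4,5-trimethoxybenzyl)but-3-yn-1-ol | OC[C@@H](C#Cc1ccc(OC)c(OC)c1)Cc1cc(OC)c(OC)c(OC)c1
A8 | alternative 3 | (R,E)-3-(3,4-dimethoxybenzylidene)-4-(3,4,5-trimethoxybenzyl)oxolan-2-one | COc1ccc(/C=C2/C(=O)OC[C@@H]2Cc2cc(OC)c(OC)c(OC)c2)cc1OC
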